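**Strategy.** Everything rests on disconnecting the bond between the benzylic carbon C3 of the propanoic acid chain and C1 of the 3,4-dihydroxyphenyl ring, made at the alkene oxidation level. Since C2 bears the feruloyl ester next to the C1 carboxyl, the C2–C3 unit is the O-feruloyl enol of a pyruvate ester: tert-butyl 2-(feruloyloxy)acrylate, available from tert-butyl pyruvate. A Mizoroki–Heck arylation of its terminal =CH2 with the acetonide of 4-bromocatechol joins both halves in one operation, whatever the alkene geometry. The target's own feruloyl carbonyl then serves as chelating handle for an E/Z-convergent rhodium-catalysed asymmetric hydrogenation that sets the single (R) centre.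

Key step: step 3

Assumption (chemistry): (R,R)-Et-DuPhos–Rh is taken to give the (2R)-acyloxy ester from 8, the sense established for α-(acyloxy)acrylates; the antipodal ligand would be used if the sense were opposite.

Step 1
Reactants: 1 (E)-ferulic acid
Product: 3 (2E)-3-[4-(tert-butyldimethylsilyloxy)-3-methoxyphenyl]prop-2-enoic acid, via bis-silylated ferulate 2 (not isolated)
Conditions: TBSCl (2.3 equiv), imidazole (5 equiv), DMF, rt; then AcOH/THF/H2O (3:1:1), rt
Reagents that add atoms: tert-butyldimethylsilyl chloride (TBSCl), CC(C)(C)[Si](C)(C)Cl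
Why: Standard silyl protection silylates both the phenol and the acid, and the silyl ester, far more labile than the aryl silyl ether, should then be hydrolysed selectively by aqueous acetic acid with the (E)-alkene untouched.

Step 2
Reactants: 3 (2E)-3-[4-(tert-butyldimethylsilyloxy)-3-methoxyphenyl]prop-2-enoic acid; 4 tert-butyl pyruvate
Product: 6 tert-butyl 2-{[(2E)-3-[4-(tert-butyldimethylsilyloxy)-3-methoxyphenyl]prop-2-enoyl]oxy}prop-2-enoate, via acid chloride 5 (not isolated)
Conditions: (COCl)2 (1.2 equiv), DMF (cat.), CH2Cl2, 0 °C → rt, evaporate; then 4 (1.5 equiv), Et3N (1.5 equiv), DMAP (5 mol %), CH2Cl2, −10 → 0 °C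
Reagents that add atoms: none
Why: Acid chloride formation followed by amine-mediated O-acylation of the pyruvate enolate is the standard enol-ester synthesis of 2-(acyloxy)acrylates; the cinnamoyl chloride has no enolisable α-hydrogen, so ketene formation cannot compete, and no stereocentre is formed.

Step 3
Reactants: 6 tert-butyl 2-{[(2E)-3-[4-(tert-butyldimethylsilyloxy)-3-methoxyphenyl]prop-2-enoyl]oxy}prop-2-enoate; 7 5-bromo-2,2-dimethyl-1,3-benzodioxole
Product: 8 tert-butyl (2Z)-3-(2,2-dimethyl-1,3-benzodioxol-5-yl)-2-{[(2E)-3-[4-(tert-butyldimethylsilyloxy)-3-methoxyphenyl]prop-2-enoyl]oxy}prop-2-enoate (Z isomer expected; any E isomer is carried on)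
Conditions: 7 (1.2 equiv), Pd2(dba)3 (2.5 mol %), [HP(t-Bu)3]BF4 (10 mol %), Cy2NMe (1.5 equiv), 1,4-dioxane, 70 °C
Reagents that add atoms: none
Why: Oxidative addition of the Ar–Br bond of 7 to Pd(0)–P(t-Bu)3 is followed by syn-carbopalladation of the unsubstituted =CH2 terminus of the enol ester in 6 (aryl to C3, Pd to the acyloxy-bearing C2), syn-β-hydride elimination of a new benzylic hydrogen and base-assisted return to Pd(0) (Mizoroki–Heck reaction). The closest known reaction type is the Heck arylation of α-heteroatom-substituted acrylates such as 2-acetamidoacrylates, and of methacrylates, with aryl bromides under Pd/P(t-Bu)3/amine-base conditions. No ring is closed and no stereocentre is formed; the geometry of the trisubstituted alkene (Z expected, aryl trans to the ester) is of no consequence because step 4 converges both isomers. The step needs site selectivity between the two alkenes of 6 and a single regiochemistry: the 1,1-disubstituted terminal alkene should insert far faster than the 1,2-disubstituted, electron-rich cinnamoyl alkene, and the aryl group adds to the unhindered CH2. After insertion the only β-hydrogens are benzylic and the acyloxy group sits α to palladium, so neither an isomeric alkene nor β-heteroatom elimination is possible. The bulky tertiary amine base cannot be acylated by the enol ester.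

Step 4
Reactants: 8 tert-butyl (2Z)-3-(2,2-dimethyl-1,3-benzodioxol-5-yl)-2-{[(2E)-3-[4-(tert-butyldimethylsilyloxy)-3-methoxyphenyl]prop-2-enoyl]oxy}prop-2-enoate
Product: 9 tert-butyl (2R)-3-(2,2-dimethyl-1,3-benzodioxol-5-yl)-2-{[(2E)-3-[4-(tert-butyldimethylsilyloxy)-3-methoxyphenyl]prop-2-enoyl]oxy}propanoate
Conditions: [Rh(cod)((R,R)-Et-DuPhos)]OTf (2 mol %), H2 (4 bar), degassed MeOH/THF (4:1), 25 °C
Reagents that add atoms: none
Why: In this rhodium–bisphosphine asymmetric hydrogenation of an α-(acyloxy)acrylate the enol C=C and the feruloyl C=O chelate the cationic Rh centre, the C2-symmetric (R,R)-Et-DuPhos ligand fixes the face of hydrogen delivery to C2 so that the (R) centre should form from either alkene isomer, and the cinnamoyl alkene, which cannot chelate, should remain.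

Step 5
Reactants: 9 tert-butyl (2R)-3-(2,2-dimethyl-1,3-benzodioxol-5-yl)-2-{[(2E)-3-[4-(tert-butyldimethylsilyloxy)-3-methoxyphenyl]prop-2-enoyl]oxy}propanoate
Product: 10 (2R)-3-(3,4-dihydroxyphenyl)-2-{[(2E)-3-(4-hydroxy-3-methoxyphenyl)prop-2-enoyl]oxy}propanoic acid
Conditions: TFA/H2O (9:1), 0 °C → rt, Ar; evaporation, reverse-phase chromatography
Reagents that add atoms: none
Why: Global acidolysis should cleave the tert-butyl ester via the tert-butyl cation, the catechol acetonide by ketal hydrolysis and the aryl silyl ether by protodesilylation, under conditions that do not endanger the α-acyloxy stereocentre, the ester linkage or the (E)-alkene.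

**Compound list**

1 | (E)-ferulic acid, (2E)-3-(4-hydroxy-3-methoxyphenyl)prop-2-enoic acid | COc1cc(/C=C/C(=O)O)ccc1O | starting material
2 | tert-butyldimethylsilyl (2E)-3-[4-(tert-butyldimethylsilyloxy)-3-methoxyphenyl]prop-2-enoate | COc1cc(/C=C/C(=O)O[Si](C)(C)C(C)(C)C)ccc1O[Si](C)(C)C(C)(C)C | intermediate
3 | (2E)-3-[4-(tert-butyldimethylsilyloxy)-3-methoxyphenyl]prop-2-enoic acid | COc1cc(/C=C/C(=O)O)ccc1O[Si](C)(C)C(C)(C)C | intermediate
4 | tert-butyl pyruvate (tert-butyl 2-oxopropanoate) | CC(=O)C(=O)OC(C)(C)C | starting material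
5 | (2E)-3-[4-(tert-butyldimethylsilyloxy)-3-methoxyphenyl]prop-2-enoyl chloride | COc1cc(/C=C/C(=O)Cl)ccc1O[Si](C)(C)C(C)(C)C | intermediate
6 | tert-butyl 2-{[(2E)-3-[4-(tert-butyldimethylsilyloxy)-3-methoxyphenyl]prop-2-enoyl]oxy}prop-2-enoate | COc1cc(/C=C/C(=O)OC(=C)C(=O)OC(C)(C)C)ccc1O[Si](C)(C)C(C)(C)C | intermediate
7 | 5-bromo-2,2-dimethyl-1,3-benzodioxole | CC1(C)Oc2ccc(Br)cc2O1 | starting material
8 | tert-butyl (2Z)-3-(2,2-dimethyl-1,3-benzodioxol-5-yl)-2-{[(2E)-3-[4-(tert-butyldimethylsilyloxy)-3-methoxyphenyl]prop-2-enoyl]oxy}prop-2-enoate | COc1cc(/C=C/C(=O)O/C(=C\c2ccc3OC(C)(C)Oc3c2)C(=O)OC(C)(C)C)ccc1O[Si](C)(C)C(C)(C)C | intermediate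
9 | tert-butyl (2R)-3-(2,2-dimethyl-1,3-benzodioxol-5-yl)-2-{[(2E)-3-[4-(tert-butyldimethylsilyloxy)-3-methoxyphenyl]prop-2-enoyl]oxy}propanoate | COc1cc(/C=C/C(=O)O[C@H](Cc2ccc3OC(C)(C)Oc3c2)C(=O)OC(C)(C)C)ccc1O[Si](C)(C)C(C)(C)C | intermediate
10 | (2R)-3-(3,4-dihydroxyphenyl)-2-{[(2E)-3-(4-hydroxy-3-methoxyphenyl)prop-2-enoyl]oxy}propanoic acid | COc1cc(/C=C/C(=O)O[C@H](Cc2ccc(O)c(O)c2)C(=O)O)ccc1O | target

**Total step count:** 5
**Longest linear sequence:** 5 steps (1 → 3 → 6 → 8 → 9 → 10)

**Steps most likely to fail**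

Step 3 (Heck arylation). Oxidative addition of the electron-rich aryl bromide may be slow, and at the temperature then needed the enol ester may be lost by acyl transfer, or the aryl–palladium species may also insert into the cinnamoyl alkene. The fallback makes the same aryl–CH2 bond by opening an epoxide and buys the stereocentre. Bromide 7 is converted with Mg in THF into (2,2-dimethyl-1,3-benzodioxol-5-yl)magnesium bromide F1. With CuI (10 mol %) in THF at −40 → −20 °C, F1 should open purchased tert-butyl (2R)-oxirane-2-carboxylate at the CH2 carbon, leaving the stereocentre untouched, to give tert-butyl (2R)-3-(2,2-dimethyl-1,3-benzodioxol-5-yl)-2-hydroxypropanoate F2. Steglich esterification of F2 with acid 3 (EDC·HCl, DMAP, CH2Cl2, 0 °C) proceeds with retention at C2. The fallback sets out from 7 and 3 and comes back to the route at 9; steps 2 to 4 are then not needed.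

Step 4 (asymmetric hydrogenation). Chemoselectivity may be lost through hydrogen uptake by the cinnamoyl alkene, or facial selectivity may be poor because the conjugated acyl group binds rhodium differently from a simple acetate. The fallback carries a saturated acyl group through the hydrogenation and exchanges it afterwards. Pyruvate 4 is O-acetylated (Ac2O, Et3N, DMAP cat., CH2Cl2) to tert-butyl 2-acetoxyprop-2-enoate F3. Heck arylation of F3 with 7 under the conditions of step 3 gives tert-butyl (2Z)-2-acetoxy-3-(2,2-dimethyl-1,3-benzodioxol-5-yl)prop-2-enoate F4. Hydrogenation with the same (R,R)-Et-DuPhos–Rh catalyst gives tert-butyl (2R)-2-acetoxy-3-(2,2-dimethyl-1,3-benzodioxol-5-yl)propanoate F5. Methanolysis of the acetate (K2CO3, MeOH, 0 °C; the tert-butyl ester is inert) gives the hydroxy ester F2, which is esterified with 3 (EDC·HCl, DMAP). The fallback sets out from 4 and 7 and comes back to the route at 9.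

Step 2 (enol ester formation). The pyruvate may self-condense under the amine base, C-acylation may compete with O-acylation, and the product may be lost by acyl transfer to DMAP. The fallback builds the enol ester by elimination instead of enolisation. Purchased racemic tert-butyl oxirane-2-carboxylate is opened with LiBr/AcOH in THF at the CH2 carbon to give tert-butyl 3-bromo-2-hydroxypropanoate F6. Esterification with 3 (EDC·HCl, DMAP, CH2Cl2) gives tert-butyl 3-bromo-2-{[(2E)-3-[4-(tert-butyldimethylsilyloxy)-3-methoxyphenyl]prop-2-enoyl]oxy}propanoate F7. DBU (CH2Cl2, 0 °C) then eliminates hydrogen bromide by removal of the acidic C2–H. The fallback sets out from 3 and comes back to the route at 6.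

**Further compounds**

F1 | step 3 | (2,2-dimethyl-1,3-benzodioxol-5-yl)magnesium bromide | Br[Mg]c1ccc2OC(C)(C)Oc2c1
F2 | step 3 | tert-butyl (2R)-3-(2,2-dimethyl-1,3-benzodioxol-5-yl)-2-hydroxypropanoate | O[C@H](Cc1ccc2OC(C)(C)Oc2c1)C(=O)OC(C)(C)C
F3 | step 4 | tert-butyl 2-acetoxyprop-2-enoate | C=C(OC(C)=O)C(=O)OC(C)(C)C
F4 | step 4 | tert-butyl (2Z)-2-acetoxy-3-(2,2-dimethyl-1,3-benzodioxol-5-yl)prop-2-enoate | CC(=O)O/C(=C\c1ccc2OC(C)(C)Oc2c1)C(=O)OC(C)(C)C
F5 | step 4 | tert-butyl (2R)-2-acetoxy-3-(2,2-dimethyl-1,3-benzodioxol-5-yl)propanoate | CC(=O)O[C@H](Cc1ccc2OC(C)(C)Oc2c1)C(=O)OC(C)(C)C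
F6 | step 2 | tert-butyl 3-bromo-2-hydroxypropanoate (racemic) | OC(CBr)C(=O)OC(C)(C)C
F7 | step 2 | tert-butyl 3-bromo-2-{[(2E)-3-[4-(tert-butyldimethylsilyloxy)-3-methoxyphenyl]prop-2-enoyl]oxy}propanoate (racemic) | COc1cc(/C=C/C(=O)OC(CBr)C(=O)OC(C)(C)C)ccc1O[Si](C)(C)C(C)(C)C
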